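**Retrosynthetic overview**

1. Target 18 ← 17 (benzyl ether) ← 15 by hydroboration of C3a=C4 ← 12 by isopropyl addition and in-flask acylation at the C3 ketone ← 11 by epoxidation of C6=C7; each of these reagents is expected to attack the face opposite the angular C8a methyl group.
2. Key disconnection: dienone 11 ← ynone 10 by an intramolecular (5+2) cycloaddition that forms the C4–C5 and C3a–C8a bonds and both carbocycles at once from a cyclopropane.
3. Enabling feature: the seven-membered ring (C3a, C4, C5, C6, C7, C8, C8a) holds the five-carbon string C5–C6(CH3)=C7–C8–C8a, the ring-opened form of a 1-isopropenylcyclopropane (ring carbons C7, C8, C8a). Beside it lies the two-carbon unit C3a=C4 conjugated to the C3 carbonyl (the alkyne of an ynone), and the chain C8a–C1–C2–C3 is a three-atom tether that closes the five-membered ring in the same event.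
4. Ynone 10 ← nerol 1: asymmetric cyclopropanation fixes C8a, the CH2OH group becomes the isopropenyl group, and the prenyl terminus is cut back to the ynone.
5. Ring order: cyclopropane (step 1), then cyclopentanone and cycloheptadiene together (step 8), then the epoxide (step 9).

Key step: step 8

Remark: bicyclic compounds carry azulene locants (C1, C2 = ring CH2; C3 = isopropyl carbinol carbon; C3a = ring-fusion CH; C4 = secondary carbinol; C5 = CH2; C6 = methyl-bearing epoxide carbon; C7 = epoxide CH; C8 = CH2; C8a = methyl-bearing ring-fusion carbon), and metal alkoxides that are only protonated on aqueous work-up are counted with their step and not numbered.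

**Step 1**
Reactants: 1 nerol, (2Z)-3,7-dimethylocta-2,6-dien-1-ol
Product: 2 [(1S,2R)-2-methyl-2-(4-methylpent-3-en-1-yl)cyclopropyl]methanol
Conditions: Et2Zn, CH2I2, DME, (4R,5R)-2-butyl-N,N,N',N'-tetramethyl-1,3,2-dioxaborolane-4,5-dicarboxamide (1.2 equiv), CH2Cl2, −10 °C to rt; aq. NH4Cl
Reagents that add atoms: diiodomethane, ICI
Why: Dioxaborolane-mediated asymmetric Simmons–Smith cyclopropanation, in which the zinc alkoxide of the allylic alcohol binds the (R,R)-dioxaborolane and Zn(CH2I)2 is delivered to one face of the proximal Z-alkene only (the distal alkene has no directing group), so that both cyclopropane stereocentres are set with CH2OH and the homoprenyl chain cis, as the Z geometry dictates.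

**Step 2**
Reactants: 2 [(1S,2R)-2-methyl-2-(4-methylpent-3-en-1-yl)cyclopropyl]methanol
Product: 4 (1S,2R)-2-methyl-2-(4-methylpent-3-en-1-yl)cyclopropane-1-carboxylic acid, via aldehyde 3 (not isolated)
Conditions: TEMPO (0.2 equiv), PhI(OAc)2 (2.2 equiv), MeCN/H2O 1:1, rt
Reagents that add atoms: water, O
Why: Oxoammonium (TEMPO) oxidation in aqueous acetonitrile takes the primary alcohol through the aldehyde hydrate to the acid without touching the trisubstituted alkene or epimerising the cyclopropane carbon.

**Step 3**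
Reactants: 4 (1S,2R)-2-methyl-2-(4-methylpent-3-en-1-yl)cyclopropane-1-carboxylic acid
Product: 5 1-[(1S,2R)-2-methyl-2-(4-methylpent-3-en-1-yl)cyclopropyl]ethan-1-one
Conditions: MeLi (2.5 equiv), Et2O, 0 °C to rt; inverse quench into cold 1 M HCl
Reagents that add atoms: methyllithium, [Li]C
Why: Addition of methyllithium to the lithium carboxylate stops at the dilithium gem-diolate, which collapses to the methyl ketone only on work-up (classical acid-to-methyl-ketone conversion), and no stereocentre is touched.

**Step 4**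
Reactants: 5 1-[(1S,2R)-2-methyl-2-(4-methylpent-3-en-1-yl)cyclopropyl]ethan-1-one
Product: 7 3-[(1R,2S)-2-acetyl-1-methylcyclopropyl]propanal, via ozonide 6 (not isolated)
Conditions: O3, CH2Cl2, −78 °C; then Me2S, −78 °C to rt
Reagents that add atoms: ozone, [O-][O+]=O
Why: Ozonolysis with reductive work-up cleaves the only alkene in the molecule to the aldehyde, while the cyclopropyl ketone is inert to ozone.

**Step 5**
Reactants: 7 3-[(1R,2S)-2-acetyl-1-methylcyclopropyl]propanal
Product: 8 1-[(1S,2R)-2-(3-hydroxypent-4-yn-1-yl)-2-methylcyclopropyl]ethan-1-one (both carbinol epimers)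
Conditions: HC≡CMgBr (1.1 equiv), THF, −78 to −40 °C; aq. NH4Cl
Reagents that add atoms: ethynylmagnesium bromide, C#C[Mg]Br
Why: Grignard addition at low temperature is chemoselective for the aldehyde over the hindered, conjugatively deactivated cyclopropyl methyl ketone, and the new carbinol centre (formed as both epimers) is erased in step 7.

**Step 6**
Reactants: 8 1-[(1S,2R)-2-(3-hydroxypent-4-yn-1-yl)-2-methylcyclopropyl]ethan-1-one
Product: 9 5-[(1R,2R)-1-methyl-2-(prop-1-en-2-yl)cyclopropyl]pent-1-yn-3-ol (both carbinol epimers)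
Conditions: Ph3PCH3Br (3.5 equiv), KOt-Bu (3.3 equiv), THF, 0 °C to rt
Reagents that add atoms: methyltriphenylphosphonium bromide, C[P+](c1ccccc1)(c1ccccc1)c1ccccc1.[Br-]
Why: Wittig methylenation of the methyl ketone with excess ylide (the propargylic alkoxide is a spectator) gives the isopropenyl group, and the cis relationship on the ring should be kept because enolisation toward a cyclopropane carbon is disfavoured by strain.

**Step 7**
Reactants: 9 5-[(1R,2R)-1-methyl-2-(prop-1-en-2-yl)cyclopropyl]pent-1-yn-3-ol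
Product: 10 5-[(1R,2R)-1-methyl-2-(prop-1-en-2-yl)cyclopropyl]pent-1-yn-3-one
Conditions: Dess–Martin periodinane, NaHCO3, CH2Cl2, 0 °C to rt
Reagents that add atoms: none
Why: Dess–Martin oxidation converts the secondary propargylic alcohol to the terminal ynone under buffered, non-nucleophilic conditions that spare the vinylcyclopropane.

**Step 8**
Reactants: 10 5-[(1R,2R)-1-methyl-2-(prop-1-en-2-yl)cyclopropyl]pent-1-yn-3-one
Product: 11 (8aR)-6,8a-dimethyl-1,2,8,8a-tetrahydroazulen-3(5H)-one
Conditions: [Rh(CO)2Cl]2 (5 mol %), toluene (0.02 M), 80 °C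
Reagents that add atoms: none
Why: Proposed new method: [Rh(CO)2Cl]2 should bind the isopropenyl group and insert monovalent rhodium into the strained cyclopropane bond between C7 and C8a, the only ring bond whose cleavage lets the three-atom tether bring the alkyne to the metal, to give an allyl(alkyl)rhodium species; the ynone then inserts into the Rh–C8a bond (5-exo-dig carbometallation, closing the cyclopentanone through the C3a–C8a bond) and C(sp2)–C(sp3) reductive elimination at the terminal allyl carbon closes the cycloheptadiene through the C4–C5 bond from an eight-membered rhodacycle, a formal intramolecular (5+2) cycloaddition. The closest known reaction types are the rhodium-catalysed intramolecular (5+2) cycloadditions of vinylcyclopropanes with alkynes tethered at the vinyl terminus and the (5+2) mode of alkenes tethered cis on the cyclopropane ring; new here are the alkyne partner in the cyclopropane-tethered series and the fully substituted cyclopropane carbon, which must pass through a tertiary alkyl–rhodium bond. No stereocentre is created: C8a is carried over from the cyclopropane with retention (oxidative addition and migratory insertion both retain configuration at carbon), so the configuration set in step 1 becomes that of the quaternary ring-fusion carbon, and the C7 stereocentre is erased as it becomes sp2. The step needs seven-ring over five-ring reductive elimination ((5+2) against (3+2)), which the cis arrangement of isopropenyl group and tether should secure by holding the allyl terminus, not its internal carbon, next to the alkenyl–rhodium bond, and it needs to outrun the thermal homo-1,5-hydrogen shift of the cis-alkyl vinylcyclopropane, which is why the temperature is kept at 80 °C or below.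

**Step 9**
Reactants: 11 (8aR)-6,8a-dimethyl-1,2,8,8a-tetrahydroazulen-3(5H)-one
Product: 12 (6R,7S,8aR)-6,7-epoxy-6,8a-dimethyl-1,2,6,7,8,8a-hexahydroazulen-3(5H)-one
Conditions: mCPBA (1.1 equiv), NaHCO3, CH2Cl2, 0 °C
Reagents that add atoms: 3-chloroperoxybenzoic acid, OOC(=O)c1cccc(Cl)c1
Why: Prilezhaev epoxidation is chemoselective for the electron-rich isolated trisubstituted alkene over the enone alkene, and the peracid should approach the face opposite the pseudo-axial C8a methyl group (homoallylic to C7), which sets C6 and C7.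

**Step 10**
Reactants: 12 (6R,7S,8aR)-6,7-epoxy-6,8a-dimethyl-1,2,6,7,8,8a-hexahydroazulen-3(5H)-one; 13 4-(benzyloxy)benzoyl chloride
Product: 15 (3R,6R,7S,8aR)-6,7-epoxy-6,8a-dimethyl-3-(propan-2-yl)-1,2,3,5,6,7,8,8a-octahydroazulen-3-yl 4-(benzyloxy)benzoate, via dichlorocerium alkoxide 14 (not isolated)
Conditions: i-PrLi (1.5 equiv), CeCl3 (1.6 equiv), THF, −78 °C; then 13 (2.0 equiv), DMAP (0.2 equiv), −78 to 0 °C
Reagents that add atoms: isopropyllithium, [Li]C(C)C; cerium trichloride, Cl[Ce](Cl)Cl (its atoms appear only in intermediate 14)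
Why: Organocerium 1,2-addition to the enolisable enone should occur from the face opposite the pseudo-axial C8a methyl group, which sets C3 with its oxygen cis to that methyl group, and the hindered tertiary alkoxide is acylated in the same flask while it is the only oxygen nucleophile in the molecule.

**Step 11**
Reactants: 15 (3R,6R,7S,8aR)-6,7-epoxy-6,8a-dimethyl-3-(propan-2-yl)-1,2,3,5,6,7,8,8a-octahydroazulen-3-yl 4-(benzyloxy)benzoate
Product: 17 (3R,3aS,4S,6R,7S,8aR)-6,7-epoxy-4-hydroxy-6,8a-dimethyl-3-(propan-2-yl)decahydroazulen-3-yl 4-(benzyloxy)benzoate, via alkylborane 16 (not isolated)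
Conditions: BH3·THF (3 equiv), THF, 0 °C to rt; then NaBO3·4H2O, THF/H2O, rt
Reagents that add atoms: borane–tetrahydrofuran, [BH3-][O+]1CCCC1 (boron appears only in intermediate 16); sodium perborate, [Na+].[Na+].O[B-]1(O)OO[B-](O)(O)OO1 (source of the hydroxyl oxygen)
Why: Hydroboration–oxidation adds H and B syn across the trisubstituted C3a=C4 alkene with boron at the less substituted C4, and attack from the face opposite the C8a methyl and C3 acyloxy groups should place C3a–H and C4–OH cis to each other and trans to the angular methyl group (trans ring fusion), while perborate oxidation proceeds with retention and should spare ester and epoxide.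

**Step 12**
Reactants: 17 (3R,3aS,4S,6R,7S,8aR)-6,7-epoxy-4-hydroxy-6,8a-dimethyl-3-(propan-2-yl)decahydroazulen-3-yl 4-(benzyloxy)benzoate
Product: 18 (3R,3aS,4S,6R,7S,8aR)-6,7-epoxy-4-hydroxy-6,8a-dimethyl-3-(propan-2-yl)decahydroazulen-3-yl 4-hydroxybenzoate
Conditions: H2 (1 atm), 10% Pd/C, EtOAc, rt
Reagents that add atoms: none
Why: Hydrogenolysis of the benzyl aryl ether under neutral conditions frees the phenol without acyl migration, epoxide opening or ester cleavage, and no stereocentre is affected.

**Compound list**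

1 | nerol, (2Z)-3,7-dimethylocta-2,6-dien-1-ol | CC(C)=CCC/C(C)=C\CO | starting material
2 | [(1S,2R)-2-methyl-2-(4-methylpent-3-en-1-yl)cyclopropyl]methanol | OC[C@H]1C[C@@]1(C)CCC=C(C)C | intermediate
3 | (1S,2R)-2-methyl-2-(4-methylpent-3-en-1-yl)cyclopropane-1-carbaldehyde | O=C[C@H]1C[C@@]1(C)CCC=C(C)C | intermediate
4 | (1S,2R)-2-methyl-2-(4-methylpent-3-en-1-yl)cyclopropane-1-carboxylic acid | OC(=O)[C@H]1C[C@@]1(C)CCC=C(C)C | intermediate
5 | 1-[(1S,2R)-2-methyl-2-(4-methylpent-3-en-1-yl)cyclopropyl]ethan-1-one | CC(=O)[C@H]1C[C@@]1(C)CCC=C(C)C | intermediate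
6 | 1-[(1S,2R)-2-[2-(5,5-dimethyl-1,2,4-trioxolan-3-yl)ethyl]-2-methylcyclopropyl]ethan-1-one (ozonide, both epimers at the trioxolane carbon) | CC(=O)[C@H]1C[C@@]1(C)CCC1OOC(C)(C)O1 | intermediate
7 | 3-[(1R,2S)-2-acetyl-1-methylcyclopropyl]propanal | CC(=O)[C@H]1C[C@@]1(C)CCC=O | intermediate
8 | 1-[(1S,2R)-2-(3-hydroxypent-4-yn-1-yl)-2-methylcyclopropyl]ethan-1-one (both carbinol epimers) | CC(=O)[C@H]1C[C@@]1(C)CCC(O)C#C | intermediate
9 | 5-[(1R,2R)-1-methyl-2-(prop-1-en-2-yl)cyclopropyl]pent-1-yn-3-ol (both carbinol epimers) | CC(=C)[C@H]1C[C@@]1(C)CCC(O)C#C | intermediate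
10 | 5-[(1R,2R)-1-methyl-2-(prop-1-en-2-yl)cyclopropyl]pent-1-yn-3-one | CC(=C)[C@H]1C[C@@]1(C)CCC(=O)C#C | intermediate
11 | (8aR)-6,8a-dimethyl-1,2,8,8a-tetrahydroazulen-3(5H)-one | O=C1CC[C@]2(C)CC=C(C)CC=C12 | intermediate
12 | (6R,7S,8aR)-6,7-epoxy-6,8a-dimethyl-1,2,6,7,8,8a-hexahydroazulen-3(5H)-one | O=C1CC[C@]2(C)C[C@@H]3O[C@]3(C)CC=C12 | intermediate
13 | 4-(benzyloxy)benzoyl chloride | O=C(Cl)c1ccc(OCc2ccccc2)cc1 | starting material
14 | dichlorocerium alkoxide of (3R,6R,7S,8aR)-6,7-epoxy-6,8a-dimethyl-3-(propan-2-yl)-1,2,3,5,6,7,8,8a-octahydroazulen-3-ol | CC(C)[C@]1(O[Ce](Cl)Cl)CC[C@]2(C)C[C@@H]3O[C@]3(C)CC=C12 | intermediate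
15 | (3R,6R,7S,8aR)-6,7-epoxy-6,8a-dimethyl-3-(propan-2-yl)-1,2,3,5,6,7,8,8a-octahydroazulen-3-yl 4-(benzyloxy)benzoate | CC(C)[C@]1(OC(=O)c2ccc(OCc3ccccc3)cc2)CC[C@]2(C)C[C@@H]3O[C@]3(C)CC=C12 | intermediate
16 | [(3R,3aR,4S,6R,7S,8aR)-3-{[4-(benzyloxy)benzoyl]oxy}-6,7-epoxy-6,8a-dimethyl-3-(propan-2-yl)decahydroazulen-4-yl]borane (boron on C4 and hydrogen on C3a, both on the face opposite the C8a methyl group) | CC(C)[C@]1(OC(=O)c2ccc(OCc3ccccc3)cc2)CC[C@]2(C)C[C@@H]3O[C@]3(C)C[C@H](B)[C@H]21 | intermediate
17 | (3R,3aS,4S,6R,7S,8aR)-6,7-epoxy-4-hydroxy-6,8a-dimethyl-3-(propan-2-yl)decahydroazulen-3-yl 4-(benzyloxy)benzoate | CC(C)[C@]1(OC(=O)c2ccc(OCc3ccccc3)cc2)CC[C@]2(C)C[C@@H]3O[C@]3(C)C[C@H](O)[C@H]21 | intermediate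
18 | (3R,3aS,4S,6R,7S,8aR)-6,7-epoxy-4-hydroxy-6,8a-dimethyl-3-(propan-2-yl)decahydroazulen-3-yl 4-hydroxybenzoate | CC(C)[C@]1(OC(=O)c2ccc(O)cc2)CC[C@]2(C)C[C@@H]3O[C@]3(C)C[C@H](O)[C@H]21 | target

**Step count and risks**

Total step count: 12. Longest linear sequence: 12 steps (1 to 18); acid chloride 13 is bought.

Steps most likely to fail:

Step 8 (bears the label "Proposed new method:"). The process at risk is the partition of the rhodacycle: reductive elimination at the internal allyl carbon would give a (3+2) bicyclo[3.3.0]octene instead of the seven-membered ring. Insertion of rhodium into the bond to the fully substituted cyclopropane carbon may also be slow, leaving room for oligomerisation of the terminal ynone or the thermal homo-1,5-hydrogen shift. The fallback uses known chemistry, sets out from 9 and comes back at 11. The alkyne of 9 is semi-hydrogenated (H2, Pd/CaCO3 poisoned with Pb(OAc)2, quinoline) to 5-[(1R,2R)-1-methyl-2-(prop-1-en-2-yl)cyclopropyl]pent-1-en-3-ol F1, which is silylated (TBSCl, imidazole) to its tert-butyldimethylsilyl ether F2. This substrate carries a plain terminal alkene tethered cis on the cyclopropane, the arrangement for which I believe the (5+2) mode of rhodium catalysis is documented (recalled, not checked), although not with a fully substituted cyclopropane carbon. Under [Rh(CO)2Cl]2 in toluene at 80 °C it should give tert-butyl{[(8aR)-6,8a-dimethyl-1,2,3,3a,4,5,8,8a-octahydroazulen-3-yl]oxy}dimethylsilane F3, whose C3 and C3a epimers are of no consequence. Desilylation (TBAF) gives the alcohol (8aR)-6,8a-dimethyl-1,2,3,3a,4,5,8,8a-octahydroazulen-3-ol F4, and Dess–Martin oxidation gives the saturated ketone (8aR)-6,8a-dimethyl-2,3a,4,5,8,8a-hexahydroazulen-3(1H)-one F5. TMSOTf/Et3N then gives the more substituted silyl enol ether {[(8aR)-6,8a-dimethyl-1,2,4,5,8,8a-hexahydroazulen-3-yl]oxy}trimethylsilane F6, and Saegusa–Ito dehydrogenation (Pd(OAc)2, MeCN) can only eliminate toward C4, so it returns to dienone 11.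

Step 10. The processes at risk are β-hydride reduction or enolisation of the enone by the secondary alkyl organometallic in place of addition, attack on the wrong face of the carbonyl, and incomplete acylation of the very hindered alkoxide. The fallback sets out from 12 and comes back at 15, and brings in the three carbons as an sp2 nucleophile. 2-Propenylmagnesium bromide with CeCl3 (THF, −78 °C), which cannot deliver a β-hydride and is less basic, is added and the alkoxide is trapped with 13 to give (3R,6R,7S,8aR)-6,7-epoxy-6,8a-dimethyl-3-(prop-1-en-2-yl)-1,2,3,5,6,7,8,8a-octahydroazulen-3-yl 4-(benzyloxy)benzoate F7. Chemoselective hydrogenation of its 1,1-disubstituted alkene (H2, RhCl(PPh3)3, benzene), which should leave the hindered trisubstituted alkene and the benzyl ether alone, returns to 15.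

Step 11. The processes at risk are attack of borane from the wrong face, competing reduction of the aryl ester, and Lewis-acid opening of the epoxide by borane. The fallback sets out from 12 and comes back at 17, and installs the C4 oxygen on the enone before C3 is built. Conjugate borylation (B2pin2, CuCl, NaOt-Bu, bis[2-(diphenylphosphino)phenyl] ether, MeOH, THF) is chemoselective for the enone and should deliver boron anti to the angular methyl group, with C3a set by protonation of the enolate, to give (3aR,4S,6R,7S,8aR)-6,7-epoxy-6,8a-dimethyl-4-(4,4,5,5-tetramethyl-1,3,2-dioxaborolan-2-yl)octahydroazulen-3(2H)-one F8. Oxidation (NaBO3·4H2O) gives the β-hydroxy ketone (3aS,4S,6R,7S,8aR)-6,7-epoxy-4-hydroxy-6,8a-dimethyloctahydroazulen-3(2H)-one F9, and silylation (TBSOTf, 2,6-lutidine) gives its tert-butyldimethylsilyl ether F10. Organocerium addition and in-flask acylation as in step 10 (i-PrLi, CeCl3; then 13) give (3R,3aS,4S,6R,7S,8aR)-4-[(tert-butyldimethylsilyl)oxy]-6,7-epoxy-6,8a-dimethyl-3-(propan-2-yl)decahydroazulen-3-yl 4-(benzyloxy)benzoate F11, and HF·pyridine returns to 17.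

**Further compounds**

F1 | step 8 | 5-[(1R,2R)-1-methyl-2-(prop-1-en-2-yl)cyclopropyl]pent-1-en-3-ol (both carbinol epimers) | CC(=C)[C@H]1C[C@@]1(C)CCC(O)C=C
F2 | step 8 | tert-butyl({5-[(1R,2R)-1-methyl-2-(prop-1-en-2-yl)cyclopropyl]pent-1-en-3-yl}oxy)dimethylsilane | CC(=C)[C@H]1C[C@@]1(C)CCC(O[Si](C)(C)C(C)(C)C)C=C
F3 | step 8 | tert-butyl{[(8aR)-6,8a-dimethyl-1,2,3,3a,4,5,8,8a-octahydroazulen-3-yl]oxy}dimethylsilane (C3 and C3a epimers) | C[C@]12CCC(O[Si](C)(C)C(C)(C)C)C1CCC(C)=CC2
F4 | step 8 | (8aR)-6,8a-dimethyl-1,2,3,3a,4,5,8,8a-octahydroazulen-3-ol (C3 and C3a epimers) | C[C@]12CCC(O)C1CCC(C)=CC2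
F5 | step 8 | (8aR)-6,8a-dimethyl-2,3a,4,5,8,8a-hexahydroazulen-3(1H)-one (C3a epimers) | C[C@]12CCC(=O)C1CCC(C)=CC2
F6 | step 8 | {[(8aR)-6,8a-dimethyl-1,2,4,5,8,8a-hexahydroazulen-3-yl]oxy}trimethylsilane | C[C@]12CCC(O[Si](C)(C)C)=C1CCC(C)=CC2
F7 | step 10 | (3R,6R,7S,8aR)-6,7-epoxy-6,8a-dimethyl-3-(prop-1-en-2-yl)-1,2,3,5,6,7,8,8a-octahydroazulen-3-yl 4-(benzyloxy)benzoate | CC(=C)[C@]1(OC(=O)c2ccc(OCc3ccccc3)cc2)CC[C@]2(C)C[C@@H]3O[C@]3(C)CC=C12
F8 | step 11 | (3aR,4S,6R,7S,8aR)-6,7-epoxy-6,8a-dimethyl-4-(4,4,5,5-tetramethyl-1,3,2-dioxaborolan-2-yl)octahydroazulen-3(2H)-one | O=C1CC[C@]2(C)C[C@@H]3O[C@]3(C)C[C@H](B4OC(C)(C)C(C)(C)O4)[C@H]21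
F9 | step 11 | (3aS,4S,6R,7S,8aR)-6,7-epoxy-4-hydroxy-6,8a-dimethyloctahydroazulen-3(2H)-one | O=C1CC[C@]2(C)C[C@@H]3O[C@]3(C)C[C@H](O)[C@H]21
F10 | step 11 | (3aS,4S,6R,7S,8aR)-4-[(tert-butyldimethylsilyl)oxy]-6,7-epoxy-6,8a-dimethyloctahydroazulen-3(2H)-one | O=C1CC[C@]2(C)C[C@@H]3O[C@]3(C)C[C@H](O[Si](C)(C)C(C)(C)C)[C@H]21
F11 | step 11 | (3R,3aS,4S,6R,7S,8aR)-4-[(tert-butyldimethylsilyl)oxy]-6,7-epoxy-6,8a-dimethyl-3-(propan-2-yl)decahydroazulen-3-yl 4-(benzyloxy)benzoate | CC(C)[C@]1(OC(=O)c2ccc(OCc3ccccc3)cc2)CC[C@]2(C)C[C@@H]3O[C@]3(C)C[C@H](O[Si](C)(C)C(C)(C)C)[C@H]21
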